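## Retrosynthetic overview

1. Isochromene numbering is used for both halves (C1, O2, C3, C4, C4a, C5–C8, C8a). The CH2 bridge is cut at C7 of the quinone methide half: vinylogous acid 20 (nucleophilic at C7) adds to the o-quinone methide released from Mannich base 22 of isochromandiol 21.
2. 20 and 21 are one isochroman skeleton at two oxidation levels, so both come from one arene, 18. DDQ oxidation at C1 turns its aryl ethyl ether into a vinylogous ester that hydrolyses to 20; NaBH4 then returns 21.
3. The carbocycle of 18 is annulated onto a preformed dihydropyran from diazoketone 12 and ethoxyethyne 13: Wolff rearrangement, [2+2] cycloaddition, 4π ring opening, then 6π closure that joins ketene carbon C8 to pyran alkene carbon C8a.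
4. Enabling feature: in the carbocycle C4a–C5–C6–C7–C8–C8a the oxygens sit 1,3 on C6 and C8 with C7 between them, and C8 is bonded to the oxygen-free ring-fusion carbon C8a. So C8 maps onto a ketene carbonyl, C6–O onto an ynol ether, and C4a=C8a onto an alkene already inside the pyran ring.
5. Ring order: pyran ring first (steps 1–4; both stereocentres from methyl (R)-3-hydroxybutanoate by anti-selective Fráter–Seebach methylation, then 6-endo-dig closure), carbocycle second (step 9). No protecting groups are used.

Key step: step 9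

Remark on tautomers: the 6-hydroxy-8-oxo and 8-hydroxy-6-oxo forms of the quinone methide are tautomers in fast exchange; they are treated as one compound and drawn as in the target.
Remark on reagents: the amide bases, Grignard reagents and LiBH(s-Bu)3 are taken as commercial solutions.

## Route

Step 1
Reactants: 1 methyl (R)-3-hydroxybutanoate
Product: 3 methyl (2R,3R)-3-hydroxy-2-methylbutanoate, via dilithium dianion 2 (not isolated)
Conditions: LiN(i-Pr)2 (2.2 equiv), THF, −78 → −20 °C; MeI, −78 → 0 °C; aq. NH4Cl
Reagents that add atoms: iodomethane, CI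
Why: Fráter–Seebach alkylation: the lithium-chelated alkoxide–enolate 2 should take up the methyl group on the face opposite to the C3 methyl group, so the existing (3R) carbinol centre sets the new C2 centre anti, i.e. (2R).

Step 2
Reactants: 3 methyl (2R,3R)-3-hydroxy-2-methylbutanoate
Product: 4 (2R,3R)-3-hydroxy-N-methoxy-N,2-dimethylbutanamide
Conditions: MeNH(OMe)·HCl, i-PrMgCl, THF, −20 → 0 °C
Reagents that add atoms: N,O-dimethylhydroxylamine hydrochloride, CNOC.Cl
Why: Weinreb amide formation by aminolysis of the ester with the chloromagnesium amide, which tolerates the free hydroxyl as its magnesium alkoxide and at this temperature should not epimerise the α-centre.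

Step 3
Reactants: 4 (2R,3R)-3-hydroxy-N-methoxy-N,2-dimethylbutanamide
Product: 5 (4R,5R)-5-hydroxy-4-methylhex-1-yn-3-one
Conditions: HC≡CMgBr (3 equiv), THF, 0 °C → rt; cold aq. NaHSO4
Reagents that add atoms: ethynylmagnesium bromide, C#C[Mg]Br
Why: Weinreb ketone synthesis: the chelated tetrahedral adduct stops at mono-addition and releases the ynone only on the acidic quench, which also keeps the liberated amine from adding to the ynone.

Step 4
Reactants: 5 (4R,5R)-5-hydroxy-4-methylhex-1-yn-3-one
Product: 6 (2R,3R)-2,3-dimethyl-2,3-dihydro-4H-pyran-4-one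
Conditions: AgOTf (10 mol %), CH2Cl2, rt
Reagents that add atoms: none
Why: Silver-catalysed 6-endo-dig oxa-Michael cyclisation of a β-hydroxy ynone; no stereocentre is touched, and the trans-2,3-dimethyl (diequatorial) arrangement is the more stable one, so enolisation at C3 would be harmless.

Step 5
Reactants: 6 (2R,3R)-2,3-dimethyl-2,3-dihydro-4H-pyran-4-one
Product: 8 (2R,3R)-2,3-dimethyl-3,6-dihydro-2H-pyran-4-yl trifluoromethanesulfonate, via lithium enolate 7 (not isolated)
Conditions: LiBH(s-Bu)3 (L-Selectride), THF, −78 °C; then PhNTf2, −78 °C → rt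
Reagents that add atoms: N-phenylbis(trifluoromethanesulfonimide), O=S(=O)(N(c1ccccc1)S(=O)(=O)C(F)(F)F)C(F)(F)F
Why: Conjugate hydride reduction of the vinylogous ester gives the regiodefined enolate 7, which is O-triflated in situ, so the double bond is fixed on the side away from the methyl-bearing α-carbon (the future C4a=C8a bond).

Step 6
Reactants: 8 (2R,3R)-2,3-dimethyl-3,6-dihydro-2H-pyran-4-yl trifluoromethanesulfonate
Product: 9 (2R,3S)-N-methoxy-N,2,3-trimethyl-3,6-dihydro-2H-pyran-4-carboxamide
Conditions: Pd(OAc)2 (5 mol %), Xantphos (6 mol %), CO (1 atm), MeNH(OMe)·HCl, Et3N, DMF, 60 °C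
Reagents that add atoms: carbon monoxide, [C-]#[O+]; N,O-dimethylhydroxylamine hydrochloride, CNOC.Cl
Why: Palladium-catalysed aminocarbonylation of an alkenyl triflate (oxidative addition, CO insertion, aminolysis of the acylpalladium species), a reaction that does not involve the allylic stereocentre.

Step 7
Reactants: 9 (2R,3S)-N-methoxy-N,2,3-trimethyl-3,6-dihydro-2H-pyran-4-carboxamide
Product: 10 1-[(2R,3S)-2,3-dimethyl-3,6-dihydro-2H-pyran-4-yl]propan-1-one
Conditions: EtMgBr, THF, −20 → 0 °C; aq. NH4Cl
Reagents that add atoms: ethylmagnesium bromide, CC[Mg]Br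
Why: Weinreb ketone synthesis: 1,2-addition to the unsaturated amide gives a stable chelate, so the enone appears only on work-up and is not exposed to the Grignard reagent.

Step 8
Reactants: 10 1-[(2R,3S)-2,3-dimethyl-3,6-dihydro-2H-pyran-4-yl]propan-1-one
Product: 12 2-diazo-1-[(2R,3S)-2,3-dimethyl-3,6-dihydro-2H-pyran-4-yl]propan-1-one, via trifluoroacetyl diketone 11 (not isolated)
Conditions: LiN(SiMe3)2, THF, −78 °C; CF3CO2CH2CF3; then MsN3, Et3N, H2O (1 equiv), MeCN, rt
Reagents that add atoms: methanesulfonyl azide, CS(=O)(=O)N=[N+]=[N-] (the N2 unit of 12); 2,2,2-trifluoroethyl trifluoroacetate, O=C(OCC(F)(F)F)C(F)(F)F (the trifluoroacetyl group of 11 only)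
Why: Detrifluoroacetylative diazo transfer: kinetic deprotonation on the ethyl side and Claisen trifluoroacetylation activate that carbon, and the sulfonyl azide then delivers the diazo group with loss of the trifluoroacetyl group as the sulfonamide.

Step 9
Reactants: 12 2-diazo-1-[(2R,3S)-2,3-dimethyl-3,6-dihydro-2H-pyran-4-yl]propan-1-one; 13 ethoxyethyne
Product: 18 (3R,4S)-6-ethoxy-3,4,5-trimethyl-3,4-dihydro-1H-isochromen-8-ol, via vinylketene 14 (not isolated), via 4-alkenylcyclobutenone 15 (not isolated), via dienylketene 16 (not isolated), via cyclohexadienone 17 (not isolated)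
Conditions: 13 (3 equiv), hν (254 nm), ClCH2CH2Cl, rt; then 80 °C
Reagents that add atoms: none
Why: Danheiser benzannulation in its photochemical Wolff variant: irradiation of 12 expels N2 and the dihydropyranyl group migrates to give vinylketene 14, whose carbonyl carbon (the future C8) is attacked by the nucleophilic CH terminus of ethoxyethyne in a [2+2] cycloaddition that gives cyclobutenone 15. On heating, 15 opens by reversible conrotatory 4π electrocyclic ring opening to dienylketene 16, and a thermally allowed disrotatory 6π electrocyclisation (six-membered ring) joins ketene carbon C8 to the pyran alkene carbon C8a to give dienone 17, which tautomerises to phenol 18. The step makes four of the six bonds of the carbocycle (C4a–C5 by the Wolff shift, C5–C6 and C7–C8 by the [2+2], C8–C8a by the electrocyclisation) and fuses it to the pyran ring. No lasting stereocentre is created: the quaternary carbon of 15 and C8a–H of 17 are erased by ring opening and tautomerisation, and C3 and C4 are never enolisable or part of a reacting π system, so they should be carried through unchanged. The selectivity needed is regiochemical and is fixed by the polarity of the ynol ether (oxygen ends on C6 beside the C5 methyl group, hydrogen on C7 between the two oxygens); only the isomer of 16 with the ketene arm cis to the pyranyl group can cyclise and the reversible opening of 15 funnels material through it, while C1 lies trans to the ketene across C4a=C8a, which rules out a 1,5-hydrogen shift.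

Step 10
Reactants: 18 (3R,4S)-6-ethoxy-3,4,5-trimethyl-3,4-dihydro-1H-isochromen-8-ol
Product: 20 (3R,4S)-6-hydroxy-3,4,5-trimethyl-3,4-dihydro-8H-isochromen-8-one, via ethoxy quinone methide 19 (not isolated)
Conditions: DDQ (1.05 equiv), CH2Cl2, 0 °C; then 1 M HCl, THF–H2O, 40 °C
Reagents that add atoms: water, O
Why: DDQ should abstract hydride from C1 (benzylic, α to the ring oxygen, ortho to the hydroxyl and para to the ethoxy group) to give o-quinone methide 19, in which the former aryl ethyl ether is a vinylogous ester that is hydrolysed by addition–elimination of water at C6 (benzylic ether oxidation to a quinone methide followed by vinylogous ester hydrolysis).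

Step 11
Reactants: 20 (3R,4S)-6-hydroxy-3,4,5-trimethyl-3,4-dihydro-8H-isochromen-8-one
Product: 21 (3R,4S)-3,4,5-trimethyl-3,4-dihydro-1H-isochromene-6,8-diol
Conditions: NaBH4, EtOH, 0 °C; AcOH quench
Reagents that add atoms: none
Why: Conjugate (1,6) hydride addition to C1 of the quinone methide re-aromatises the ring, the usual behaviour of citrinin-type quinone methides toward borohydride, and touches neither stereocentre.

Step 12
Reactants: 21 (3R,4S)-3,4,5-trimethyl-3,4-dihydro-1H-isochromene-6,8-diol
Product: 22 (3R,4S)-7-[(dimethylamino)methyl]-3,4,5-trimethyl-3,4-dihydro-1H-isochromene-6,8-diol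
Conditions: Me2N=CH2 I (Eschenmoser's salt, 1.05 equiv), MeCN, 0 °C → rt; aq. NaHCO3
Reagents that add atoms: N,N-dimethylmethyleneiminium iodide, C=[N+](C)C.[I-]
Why: Mannich reaction (electrophilic aromatic substitution) at C7, the only free ring position and the one activated by both flanking hydroxyl groups.

Step 13
Reactants: 22 (3R,4S)-7-[(dimethylamino)methyl]-3,4,5-trimethyl-3,4-dihydro-1H-isochromene-6,8-diol; 20 (3R,4S)-6-hydroxy-3,4,5-trimethyl-3,4-dihydro-8H-isochromen-8-one
Product: 24 (3R,4S)-7-{[(3R,4S)-6,8-dihydroxy-3,4,5-trimethyl-3,4-dihydro-1H-isochromen-7-yl]methyl}-6-hydroxy-3,4,5-trimethyl-3,4-dihydro-8H-isochromen-8-one, via o-quinone methide 23 (not isolated)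
Conditions: 20 (1.2 equiv), 1,4-dioxane, 90 °C, argon sweep; dilute aq. HCl wash
Reagents that add atoms: none
Why: The acidic vinylogous acid 20 protonates the Mannich base, dimethylamine is lost to give o-quinone methide 23, and the anion of 20 adds through C7 (Michael addition of a cyclic 1,3-dicarbonyl-type nucleophile to an o-quinone methide), which re-aromatises the diol half and leaves the open C-alkylated form after tautomerisation.

## Compound list

1 | methyl (R)-3-hydroxybutanoate | C[C@@H](O)CC(=O)OC | starting material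
2 | dilithium alkoxide–enolate dianion of 1 (chelated) | [Li+].[Li+].[O-][C@H](C)/C=C(\[O-])OC | intermediate
3 | methyl (2R,3R)-3-hydroxy-2-methylbutanoate | O[C@H](C)[C@H](C(=O)OC)C | intermediate
4 | (2R,3R)-3-hydroxy-N-methoxy-N,2-dimethylbutanamide | O[C@H](C)[C@H](C(=O)N(C)OC)C | intermediate
5 | (4R,5R)-5-hydroxy-4-methylhex-1-yn-3-one | O[C@H](C)[C@H](C(=O)C#C)C | intermediate
6 | (2R,3R)-2,3-dimethyl-2,3-dihydro-4H-pyran-4-one | O=C1C=CO[C@H](C)[C@H]1C | intermediate
7 | lithium (2R,3R)-2,3-dimethyl-3,6-dihydro-2H-pyran-4-olate | [Li+].[O-]C1=CCO[C@H](C)[C@H]1C | intermediate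
8 | (2R,3R)-2,3-dimethyl-3,6-dihydro-2H-pyran-4-yl trifluoromethanesulfonate | O=S(=O)(OC1=CCO[C@H](C)[C@H]1C)C(F)(F)F | intermediate
9 | (2R,3S)-N-methoxy-N,2,3-trimethyl-3,6-dihydro-2H-pyran-4-carboxamide | CON(C)C(=O)C1=CCO[C@H](C)[C@H]1C | intermediate
10 | 1-[(2R,3S)-2,3-dimethyl-3,6-dihydro-2H-pyran-4-yl]propan-1-one | CCC(=O)C1=CCO[C@H](C)[C@H]1C | intermediate
11 | 1-[(2R,3S)-2,3-dimethyl-3,6-dihydro-2H-pyran-4-yl]-4,4,4-trifluoro-2-methylbutane-1,3-dione (both epimers at C2) | CC(C(=O)C(F)(F)F)C(=O)C1=CCO[C@H](C)[C@H]1C | intermediate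
12 | 2-diazo-1-[(2R,3S)-2,3-dimethyl-3,6-dihydro-2H-pyran-4-yl]propan-1-one | CC(=[N+]=[N-])C(=O)C1=CCO[C@H](C)[C@H]1C | intermediate
13 | ethoxyethyne (ethoxyacetylene) | CCOC#C | starting material
14 | 2-[(2R,3S)-2,3-dimethyl-3,6-dihydro-2H-pyran-4-yl]prop-1-en-1-one (vinylketene) | CC(=C=O)C1=CCO[C@H](C)[C@H]1C | intermediate
15 | 3-ethoxy-4-methyl-4-[(2R,3S)-2,3-dimethyl-3,6-dihydro-2H-pyran-4-yl]cyclobut-2-en-1-one (both epimers at C4) | CCOC1=CC(=O)C1(C)C2=CCO[C@H](C)[C@H]2C | intermediate
16 | 3-ethoxy-4-[(2R,3S)-2,3-dimethyl-3,6-dihydro-2H-pyran-4-yl]penta-1,3-dien-1-one (dienylketene) | CCOC(C=C=O)=C(C)C1=CCO[C@H](C)[C@H]1C | intermediate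
17 | (3R,4S)-6-ethoxy-3,4,5-trimethyl-3,4-dihydro-1H-isochromen-8(8aH)-one (both epimers at C8a) | O=C1C=C(OCC)C(C)=C2C1CO[C@H](C)[C@H]2C | intermediate
18 | (3R,4S)-6-ethoxy-3,4,5-trimethyl-3,4-dihydro-1H-isochromen-8-ol | Oc1cc(OCC)c(C)c2c1CO[C@H](C)[C@H]2C | intermediate
19 | (3R,4S)-6-ethoxy-3,4,5-trimethyl-3,4-dihydro-8H-isochromen-8-one | CC1=C2C(=CO[C@H](C)[C@H]2C)C(=O)C=C1OCC | intermediate
20 | (3R,4S)-6-hydroxy-3,4,5-trimethyl-3,4-dihydro-8H-isochromen-8-one (decarboxycitrinin) | CC1=C2C(=CO[C@H](C)[C@H]2C)C(=O)C=C1O | intermediate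
21 | (3R,4S)-3,4,5-trimethyl-3,4-dihydro-1H-isochromene-6,8-diol | Oc1cc(O)c(C)c2c1CO[C@H](C)[C@H]2C | intermediate
22 | (3R,4S)-7-[(dimethylamino)methyl]-3,4,5-trimethyl-3,4-dihydro-1H-isochromene-6,8-diol | CN(C)Cc1c(O)c(C)c2c(c1O)CO[C@H](C)[C@H]2C | intermediate
23 | (3R,4S)-6-hydroxy-3,4,5-trimethyl-7-methylidene-3,4-dihydro-1H-isochromen-8(7H)-one | C=C1C(O)=C(C)C2=C(C1=O)CO[C@H](C)[C@H]2C | intermediate
24 | Dicitrinone I, (3R,4S)-7-{[(3R,4S)-6,8-dihydroxy-3,4,5-trimethyl-3,4-dihydro-1H-isochromen-7-yl]methyl}-6-hydroxy-3,4,5-trimethyl-3,4-dihydro-8H-isochromen-8-one | CC1=C2C(=CO[C@H](C)[C@H]2C)C(=O)C(Cc2c(O)c(C)c3c(c2O)CO[C@H](C)[C@H]3C)=C1O | target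

## Step count and risks

Total step count: 13. Longest linear sequence: 13 (20 is used twice, as the precursor of 21 and as the coupling partner in step 13).

Steps most likely to fail:

**Step 9.** The vinylketene may be consumed by dimerisation or by acylating the phenolic product faster than the alkyne captures it, or irradiation may damage the enone before the Wolff rearrangement occurs. The fallback closes the same C8–C8a bond from an acylketene made thermally. It sets out from triflate 8. Palladium-catalysed coupling with the Reformatsky reagent BrZnCH(CH3)CO2t-Bu (Pd(PPh3)4, THF) should give tert-butyl 2-[(2R,3S)-2,3-dimethyl-3,6-dihydro-2H-pyran-4-yl]propanoate F1. CF3CO2H should cleave it to 2-[(2R,3S)-2,3-dimethyl-3,6-dihydro-2H-pyran-4-yl]propanoic acid F2. Meldrum's acid with DCC and DMAP should then give the acyl Meldrum's acid F3. Heating F3 in dilute toluene at 110 °C should expel acetone and CO2 to give acylketene F4; its dienol tautomer, hydroxydienylketene F5, should close by 6π electrocyclisation to dienone F6, the keto tautomer of 21. The fallback comes back to the route at 21. 20 would then be made from 21 with DDQ (1 equiv), and steps 12 and 13 follow unchanged.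

**Step 10.** Hydrolysis of the vinylogous ester may lag behind reversible hydration at C1 and self-condensation of the quinone methide, or DDQ may attack the C5 methyl group. The fallback removes the ethyl group at the arene level and reverses the order in which the two oxidation levels are reached. It sets out from 18: nucleophilic de-ethylation (NaSEt, DMF, 140 °C; substitution at the ethyl carbon, to which the cyclic benzylic ether is inert) should give 21 directly, and DDQ (1 equiv) would then convert part of 21 into 20. The route is rejoined at 21 and 20; no new compound is made.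

**Step 13.** The o-quinone methide may be captured at oxygen instead of at C7, or the liberated amine and 20 may condense at C1, so that C-alkylation is not the main path. The fallback forms the bridge between two reduced units and oxidises last. It sets out from 22 and 21: heating in toluene at 100 °C should give the symmetric bis(isochromanyl)methane F7 by the same o-quinone methide chemistry with the more robust resorcinol nucleophile. DDQ (1 equiv, 1,4-dioxane, 0 °C) should then oxidise one of the two equivalent halves at C1 to give 24 directly. This oxidation is statistical, so unreacted F7 would be recycled. The fallback comes back to the route at 24.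

## Further compounds

F1 | step 9 | tert-butyl 2-[(2R,3S)-2,3-dimethyl-3,6-dihydro-2H-pyran-4-yl]propanoate (both epimers at C2) | CC(C(=O)OC(C)(C)C)C1=CCO[C@H](C)[C@H]1C
F2 | step 9 | 2-[(2R,3S)-2,3-dimethyl-3,6-dihydro-2H-pyran-4-yl]propanoic acid (both epimers at C2) | CC(C(=O)O)C1=CCO[C@H](C)[C@H]1C
F3 | step 9 | 5-{1-hydroxy-2-[(2R,3S)-2,3-dimethyl-3,6-dihydro-2H-pyran-4-yl]propylidene}-2,2-dimethyl-1,3-dioxane-4,6-dione | CC(C(O)=C1C(=O)OC(C)(C)OC1=O)C2=CCO[C@H](C)[C@H]2C
F4 | step 9 | 4-[(2R,3S)-2,3-dimethyl-3,6-dihydro-2H-pyran-4-yl]pent-1-ene-1,3-dione (acylketene) | CC(C(=O)C=C=O)C1=CCO[C@H](C)[C@H]1C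
F5 | step 9 | 3-hydroxy-4-[(2R,3S)-2,3-dimethyl-3,6-dihydro-2H-pyran-4-yl]penta-1,3-dien-1-one (hydroxydienylketene) | O=C=CC(O)=C(C)C1=CCO[C@H](C)[C@H]1C
F6 | step 9 | (3R,4S)-6-hydroxy-3,4,5-trimethyl-3,4-dihydro-1H-isochromen-8(8aH)-one | O=C1C=C(O)C(C)=C2C1CO[C@H](C)[C@H]2C
F0 | step 10 | none | none
F7 | step 13 | bis[(3R,4S)-6,8-dihydroxy-3,4,5-trimethyl-3,4-dihydro-1H-isochromen-7-yl]methane | Oc1c(Cc2c(O)c(C)c3c(c2O)CO[C@H](C)[C@H]3C)c(O)c(C)c2c1CO[C@H](C)[C@H]2C
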